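**Plan**
- Retrosynthesis: each guaiacylglycerol arm is cut at C7–C8 (aldol) and at O–C8 (O-alkylation with a chloroacetyl imide); the core is cut at both aryl–C7/C7′ bonds, then at C8–C8′.
- Forward: C8–C8′ is made first by enolate dimerisation, ozonolysis closes both oxolane rings as a cis-fused bis-lactol, and both syringyl rings are attached in one two-directional C-arylation. The core is then desymmetrised, arm C is grown on one phenol, and arm B is grown on the other with arm A already attached to its aldehyde.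
- Enabling feature: both aryl–C7 and aryl–C7′ bonds lie on the convex face of the cis-fused 3,7-dioxabicyclo[3.3.0]octane (rings C7–O–C9′–C8′–C8 and C7′–O–C9–C8–C8′), so C8/C8′, fixed before any aryl group is present, can direct both arylations.
- Stereochemistry: C8/C8′ from the (R)-oxazolidinone in the dimerisation; C7/C7′ from exo attack on the bicyclic oxocarbenium ions; C8 of every arm from an Evans syn aldol; C7 of arm B from that aldol (threo); C7 of arms A and C by Mitsunobu inversion of the syn adduct (erythro).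

Key step: step 9

Remark: both enantiomers of 4-benzyl-3-(chloroacetyl)-1,3-oxazolidin-2-one are taken as purchasable; the two phenol oxygens (O4, O4′) of the C2-symmetric core are equivalent, so either may carry a given arm.

Shorthand in names: "syringaresinol" = (7R,7′R,8S,8′S)-syringaresinol, i.e. (1R,3aS,4R,6aS)-1,4-bis(4-hydroxy-3,5-dimethoxyphenyl)tetrahydro-1H,3H-furo[3,4-c]furan; Xc(S)/Xc(R) = (4S)-/(4R)-4-benzyl-2-oxo-1,3-oxazolidin-3-yl; G = 3-methoxy-4-(triisopropylsilyloxy)phenyl; TBS = tert-butyldimethylsilyl; TIPS = triisopropylsilyl; PNB = 4-nitrobenzoyl.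

**Step 1**
Reactants: 1 (4R)-4-benzyl-1,3-oxazolidin-2-one; 2 pent-4-enoyl chloride
Product: 3 (4R)-4-benzyl-3-(pent-4-enoyl)-1,3-oxazolidin-2-one
Conditions: n-BuLi, THF, −78 °C; then 2, −78 → 0 °C
Reagents that add atoms: none
Why: N-acylation of the lithiated oxazolidinone by the acid chloride (standard Evans imide formation) is fast at −78 °C and does not touch the terminal alkene.

**Step 2**
Reactants: 3 (two molecules), (4R)-4-benzyl-3-(pent-4-enoyl)-1,3-oxazolidin-2-one
Product: 5 (2S,3S)-1,4-bis[Xc(R)]-2,3-di(prop-2-en-1-yl)butane-1,4-dione, via lithium (Z)-enolate 4 (not isolated)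
Conditions: LiN(i-Pr)2, THF, −78 °C; then TiCl4, −78 °C → rt
Reagents that add atoms: none
Why: Oxidative enolate homocoupling, in which tetravalent titanium takes one electron per chelated (Z)-enolate and falls to trivalent titanium, joins two α-carbons on the enolate face remote from each benzyl group, so both new centres (the later C8 and C8′) should be S and the C2-symmetric dimer is separated from any unsymmetrical isomer by crystallisation or chromatography.

**Step 3**
Reactants: 5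
Product: 6 (2S,3S)-2,3-di(prop-2-en-1-yl)butane-1,4-diol
Conditions: LiBH4, MeOH, THF, 0 °C → rt
Reagents that add atoms: none
Why: LiBH4 reduces N-acyl oxazolidinones at the exocyclic carbonyl (reductive auxiliary cleavage) to primary alcohols without touching the alkenes or the α-centres, and the auxiliary is returned.

**Step 4**
Reactants: 6
Product: 7 (2S,3S)-2,3-di[(1E)-prop-1-en-1-yl]butane-1,4-diol
Conditions: RuHCl(CO)(PPh3)3 (3 mol%), toluene, 80 °C, stopped when 6 is consumed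
Reagents that add atoms: none
Why: Ruthenium-hydride alkene isomerisation (hydrometalation then β-hydride elimination) moves each terminal double bond one position to the more stable disubstituted alkene, while a second shift would need hydrometalation next to the branched C8 carbon and is slow, so the stereocentres should stay intact.

**Step 5**
Reactants: 7
Product: 9 (1S,5S)-3,7-dioxabicyclo[3.3.0]octane-2,6-diol (anomer mixture), via open-chain dialdehyde 8 (not isolated)
Conditions: O3, CH2Cl2, −78 °C; then Me2S, −78 °C → rt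
Reagents that add atoms: ozone, O=[O+][O-]
Why: Ozonolysis with reductive work-up cuts both propenyl groups down to aldehydes sitting directly on the stereocentres, and each aldehyde is trapped by the hydroxymethyl group of the neighbouring stereocentre as a five-membered lactol, the (S,S) configuration allowing only the cis-fused bicycle.

**Step 6**
Reactants: 9
Product: 10 (1S,5S)-3,7-dioxabicyclo[3.3.0]octane-2,6-diyl diacetate (anomer mixture)
Conditions: Ac2O, pyridine, DMAP (cat.), CH2Cl2, 0 °C → rt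
Reagents that add atoms: acetic anhydride, CC(=O)OC(C)=O
Why: DMAP-catalysed acetylation of the two hemiacetal hydroxyls installs the anomeric leaving groups, and the anomer mixture is acceptable because every anomer ionises to the same cation in step 9.

**Step 7**
Reactants: 11 4-bromo-2,6-dimethoxyphenol
Product: 12 2-(benzyloxy)-5-bromo-1,3-dimethoxybenzene
Conditions: BnBr, K2CO3, DMF, rt
Reagents that add atoms: benzyl bromide, BrCc1ccccc1
Why: Williamson ether synthesis on the acidic, flanked phenol gives a benzyl ether that tolerates magnesium, zinc and BF3 and can be removed later without acid.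

**Step 8**
Reactants: 12
Product: 13 [4-(benzyloxy)-3,5-dimethoxyphenyl]magnesium bromide (THF solution, titrated)
Conditions: Mg turnings (I2-activated), THF, 40 °C
Reagents that add atoms: magnesium, [Mg]
Why: Direct magnesium insertion into the aryl bromide (Grignard formation) places the metal para to the benzyloxy group, the only position from which the syringyl ring can be joined correctly.

**Step 9**
Reactants: 10 (1S,5S)-3,7-dioxabicyclo[3.3.0]octane-2,6-diyl diacetate; 13 (two molecules), [4-(benzyloxy)-3,5-dimethoxyphenyl]magnesium bromide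
Product: 15 (7R,7′R,8S,8′S)-4,4′-di-O-benzylsyringaresinol, via bis[4-(benzyloxy)-3,5-dimethoxyphenyl]zinc 14 (not isolated)
Conditions: ZnBr2 (1 equiv per 2 equiv of 13), THF, 0 °C → rt, THF largely exchanged for toluene; then 10, BF3·OEt2, CH2Cl2/toluene, −78 → −20 °C; the equation needs two molecules of 13 (one of 14) per molecule of 10, and in practice 14 is used in excess
Reagents that add atoms: none
Why: BF3·OEt2 ionises each anomeric acetate of 10 in turn to a five-membered cyclic oxocarbenium ion fused to the second oxolane ring, and one aryl group per cationic carbon is transferred from the diarylzinc 14, itself made from two molecules of 13 and ZnBr2; the closest known reaction type is the Lewis-acid-promoted C-arylation of lactol (glycosyl and furanosyl) acetates with arylzinc reagents used for C-aryl glycosides. No ring is closed: the 3,7-dioxabicyclo[3.3.0]octane is carried over intact from 10 and only the two exocyclic aryl–C7 and aryl–C7′ bonds form. Each new stereocentre (C7, then C7′) is controlled by the cis ring fusion set at C8/C8′ in step 2: the nucleophile approaches on the convex (exo) face, anti to the C8–C9 (C8′–C9′) bond of the neighbouring ring, so each aryl group ends up cis to H8/H8′ and both centres should be R. The step needs exo facial selectivity at both sites, substitution in preference to attack on the acetate carbonyl, and a single bonding site on the arene; the folded bicycle supplies the first, the soft arylzinc used in place of the Grignard reagent the second, and the carbon–metal bond para to the benzyloxy group the third. Because all anomers give the same cation and the electrophile is C2-symmetric, one reagent serves both ends.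

**Step 10**
Reactants: 15
Product: 16 (7R,7′R,8S,8′S)-4-O-benzylsyringaresinol (one free phenol)
Conditions: H2 (1 atm), 10% Pd/C, EtOAc, rt, interrupted near half conversion; recovered 15 and the bis-phenol (after re-benzylation) are recycled
Reagents that add atoms: none
Why: Hydrogenolysis of an aryl benzyl ether over Pd/C is far faster than cleavage of the ring benzylic C–O bonds, and since the two ether groups are remote and related by the C2 axis, interrupting the reaction should give a statistical mixture in which either mono-ether is the same compound 16.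

**Step 11**
Reactants: 17 vanillin
Product: 18 3-methoxy-4-(triisopropylsilyloxy)benzaldehyde
Conditions: TIPSCl, imidazole, DMF, rt
Reagents that add atoms: chlorotriisopropylsilane, CC(C)[Si](Cl)(C(C)C)C(C)C
Why: Silylation of the phenol gives a hindered aryl silyl ether that should survive carbonate, borohydride, hydrogenolysis and boron triflate and leave with fluoride at the end.

**Step 12**
Reactants: 16; 19 (4S)-4-benzyl-3-(chloroacetyl)-1,3-oxazolidin-2-one
Product: 20 4-O-benzyl-4′-O-{2-[Xc(S)]-2-oxoethyl}syringaresinol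
Conditions: K2CO3, MeCN, 40 °C
Reagents that add atoms: none
Why: Williamson ether synthesis, the phenoxide displacing chloride from the activated α-chloro imide faster than it attacks the imide carbonyl.

**Step 13**
Reactants: 20; 18
Product: 22 4-O-benzyl-4′-O-{(2S,3R)-1-[Xc(S)]-3-hydroxy-3-G-1-oxopropan-2-yl}syringaresinol, via dibutylboron (Z)-enolate 21 (not isolated)
Conditions: Bu2BOTf, i-Pr2NEt, CH2Cl2, −78 → 0 °C; 18, −78 → 0 °C; then pH 7 buffer, MeOH, 30% H2O2, 0 °C
Reagents that add atoms: none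
Why: Evans syn aldol: the (Z)-boron enolate reacts through a chair Zimmerman–Traxler transition state on the enolate face opposite the auxiliary's benzyl group, which sets C8 and C7 of arm C together as the (2S,3R) syn adduct (threo series).

**Step 14**
Reactants: 22
Product: 23 4-O-benzyl-4′-O-{(2S,3S)-1-[Xc(S)]-3-(4-nitrobenzoyloxy)-3-G-1-oxopropan-2-yl}syringaresinol
Conditions: PPh3, DIAD, 4-nitrobenzoic acid, THF, 0 °C → rt
Reagents that add atoms: 4-nitrobenzoic acid, O=C(O)c1ccc(cc1)[N+](=O)[O-]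
Why: Mitsunobu esterification: 4-nitrobenzoate displaces the oxyphosphonium at benzylic C7 by SN2 with inversion, turning the syn (threo) adduct into the erythro arrangement needed for arm C while C8 is not involved.

**Step 15**
Reactants: 23
Product: 24 4-O-benzyl-4′-O-{(1S,2R)-1,3-dihydroxy-1-G-propan-2-yl}syringaresinol
Conditions: LiBH4, MeOH, THF, 0 °C → rt
Reagents that add atoms: none
Why: LiBH4 reduces the imide carbonyl to the primary alcohol (reductive auxiliary cleavage) and cleaves the activated nitrobenzoate in the same operation, neither stereocentre being touched.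

**Step 16**
Reactants: 24
Product: 25 4-O-benzyl-4′-O-{(1S,2R)-1,3-bis(TBS-oxy)-1-G-propan-2-yl}syringaresinol
Conditions: TBSOTf, 2,6-lutidine, CH2Cl2, −78 → 0 °C
Reagents that add atoms: tert-butyldimethylsilyl triflate, CC(C)(C)[Si](C)(C)OS(=O)(=O)C(F)(F)F
Why: Silyl ether formation masks both hydroxyls so that they cannot bind the boron triflate of the later aldol, the hindered base keeping the medium non-acidic for the benzylic ethers of the core.

**Step 17**
Reactants: 25
Product: 26 4′-O-{(1S,2R)-1,3-bis(TBS-oxy)-1-G-propan-2-yl}syringaresinol (free phenol at O4)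
Conditions: H2 (1 atm), 10% Pd/C, EtOAc, rt
Reagents that add atoms: none
Why: Catalytic hydrogenolysis removes the remaining benzyl ether, the silyl ethers and the ring benzylic ethers being stable in ethyl acetate at atmospheric pressure.

**Step 18**
Reactants: 26; 19
Product: 27 4-O-{2-[Xc(S)]-2-oxoethyl}-4′-O-{(1S,2R)-1,3-bis(TBS-oxy)-1-G-propan-2-yl}syringaresinol
Conditions: K2CO3, MeCN, 40 °C
Reagents that add atoms: none
Why: Williamson ether synthesis as in step 12; the aryl TIPS ether and the alkyl TBS ethers should tolerate K2CO3 in acetonitrile.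

**Step 19**
Reactants: 28 4-hydroxy-3-methoxybenzonitrile; 29 (4R)-4-benzyl-3-(chloroacetyl)-1,3-oxazolidin-2-one
Product: 30 4-{2-[Xc(R)]-2-oxoethoxy}-3-methoxybenzonitrile
Conditions: K2CO3, MeCN, 40 °C
Reagents that add atoms: none
Why: Williamson ether synthesis; the nitrile serves as a masked aldehyde that is inert to enolisation, Mitsunobu and borohydride conditions.

**Step 20**
Reactants: 30; 18
Product: 32 4-{[(2R,3S)-1-[Xc(R)]-3-hydroxy-3-G-1-oxopropan-2-yl]oxy}-3-methoxybenzonitrile, via dibutylboron (Z)-enolate 31 (not isolated)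
Conditions: Bu2BOTf, i-Pr2NEt, CH2Cl2, −78 → 0 °C; 18, −78 → 0 °C; then pH 7 buffer, MeOH, 30% H2O2, 0 °C
Reagents that add atoms: none
Why: Evans syn aldol with the enantiomeric auxiliary, which sets C8 and C7 of arm A as the (2R,3S) syn adduct through the same chair transition state.

**Step 21**
Reactants: 32
Product: 33 4-{[(2R,3R)-1-[Xc(R)]-3-(4-nitrobenzoyloxy)-3-G-1-oxopropan-2-yl]oxy}-3-methoxybenzonitrile
Conditions: PPh3, DIAD, 4-nitrobenzoic acid, THF, 0 °C → rt
Reagents that add atoms: 4-nitrobenzoic acid, O=C(O)c1ccc(cc1)[N+](=O)[O-]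
Why: Mitsunobu inversion at benzylic C7 (SN2 by 4-nitrobenzoate) converts the syn adduct into the erythro arrangement of arm A.

**Step 22**
Reactants: 33
Product: 34 4-{[(1R,2S)-1,3-dihydroxy-1-G-propan-2-yl]oxy}-3-methoxybenzonitrile
Conditions: LiBH4, MeOH, THF, 0 °C → rt
Reagents that add atoms: none
Why: LiBH4 reductive cleavage of imide and nitrobenzoate as in step 15; an aryl nitrile is not reduced by LiBH4 under these conditions.

**Step 23**
Reactants: 34
Product: 35 4-{[(1R,2S)-1,3-bis(TBS-oxy)-1-G-propan-2-yl]oxy}-3-methoxybenzonitrile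
Conditions: TBSOTf, 2,6-lutidine, CH2Cl2, −78 → 0 °C
Reagents that add atoms: tert-butyldimethylsilyl triflate, CC(C)(C)[Si](C)(C)OS(=O)(=O)C(F)(F)F
Why: Silyl ether formation on both hydroxyls, needed so that the fragment can pass through the hydride reduction and the boron aldol without free OH groups.

**Step 24**
Reactants: 35
Product: 37 4-{[(1R,2S)-1,3-bis(TBS-oxy)-1-G-propan-2-yl]oxy}-3-methoxybenzaldehyde, via N-(diisobutylaluminio) aldimine 36 (not isolated)
Conditions: i-Bu2AlH, toluene, −78 °C; then aq. potassium sodium tartrate, rt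
Reagents that add atoms: water, O
Why: Partial reduction of a nitrile with diisobutylaluminium hydride: a single hydride adds to give the N-aluminio imine, which is stable at low temperature and is hydrolysed to the aldehyde on aqueous work-up, silyl ethers being inert.

**Step 25**
Reactants: 27; 37
Product: 39 arm B syn-aldol adduct: 4-O-{(2S,3R)-1-[Xc(S)]-3-hydroxy-1-oxo-3-(3-methoxy-4-{[(1R,2S)-1,3-bis(TBS-oxy)-1-G-propan-2-yl]oxy}phenyl)propan-2-yl} derivative of 26, via dibutylboron (Z)-enolate 38 (not isolated)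
Conditions: Bu2BOTf, i-Pr2NEt, CH2Cl2, −78 → 0 °C; 37, −78 → 0 °C; then pH 7 buffer, MeOH, 30% H2O2, 0 °C
Reagents that add atoms: none
Why: Evans syn aldol: reagent control by the (S)-auxiliary through the (Z)-boron enolate sets C8 and C7 of arm B as the (2S,3R) syn adduct, which is already the threo arrangement required, the remote stereocentres of 37 having no say.

**Step 26**
Reactants: 39
Product: 40 hexasilyl ether of the target: 4-O-{(1R,2R)-1,3-dihydroxy-1-(3-methoxy-4-{[(1R,2S)-1,3-bis(TBS-oxy)-1-G-propan-2-yl]oxy}phenyl)propan-2-yl} derivative of 26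
Conditions: LiBH4, MeOH, THF, 0 °C
Reagents that add atoms: none
Why: LiBH4 reductive cleavage of the imide gives the primary alcohol of arm B and returns the auxiliary without touching C7 or C8.

**Step 27**
Reactants: 40
Product: 41 target compound (CNP0316493.1)
Conditions: Bu4NF, AcOH, THF, 0 °C → rt
Reagents that add atoms: none
Why: Fluoride-mediated desilylation removes the four TBS and two TIPS groups in one operation, the acetic acid buffer keeping the phenoxide concentration low so that the 4-hydroxybenzylic alcohols do not ionise and the C7 configurations are kept.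

**Compound list**

1 | (4R)-4-benzyl-1,3-oxazolidin-2-one | O=C1N[C@H](Cc2ccccc2)CO1 | starting material
2 | pent-4-enoyl chloride | C=CCCC(=O)Cl | starting material
3 | (4R)-4-benzyl-3-(pent-4-enoyl)-1,3-oxazolidin-2-one | C=CCCC(=O)N1C(=O)OC[C@H]1Cc1ccccc1 | intermediate
4 | lithium (Z)-enolate of 3 | C=CC/C=C(\O[Li])N1C(=O)OC[C@H]1Cc1ccccc1 | intermediate (not isolated)
5 | (2S,3S)-1,4-bis[(4R)-4-benzyl-2-oxo-1,3-oxazolidin-3-yl]-2,3-di(prop-2-en-1-yl)butane-1,4-dione | C=CC[C@H](C(=O)N1C(=O)OC[C@H]1Cc1ccccc1)[C@H](CC=C)C(=O)N1C(=O)OC[C@H]1Cc1ccccc1 | intermediate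
6 | (2S,3S)-2,3-di(prop-2-en-1-yl)butane-1,4-diol | C=CC[C@H](CO)[C@H](CC=C)CO | intermediate
7 | (2S,3S)-2,3-di[(1E)-prop-1-en-1-yl]butane-1,4-diol | C/C=C/[C@H](CO)[C@H](/C=C/C)CO | intermediate
8 | (2S,3S)-2,3-bis(hydroxymethyl)butanedial | O=C[C@H](CO)[C@H](C=O)CO | intermediate (not isolated)
9 | (1S,5S)-3,7-dioxabicyclo[3.3.0]octane-2,6-diol, anomer mixture | OC1OC[C@@H]2[C@H]1COC2O | intermediate
10 | (1S,5S)-3,7-dioxabicyclo[3.3.0]octane-2,6-diyl diacetate, anomer mixture | CC(=O)OC1OC[C@@H]2[C@H]1COC2OC(C)=O | intermediate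
11 | 4-bromo-2,6-dimethoxyphenol | COc1cc(Br)cc(OC)c1O | starting material
12 | 2-(benzyloxy)-5-bromo-1,3-dimethoxybenzene | COc1cc(Br)cc(OC)c1OCc1ccccc1 | intermediate
13 | [4-(benzyloxy)-3,5-dimethoxyphenyl]magnesium bromide | COc1cc([Mg]Br)cc(OC)c1OCc1ccccc1 | intermediate
14 | bis[4-(benzyloxy)-3,5-dimethoxyphenyl]zinc | COc1cc([Zn]c2cc(OC)c(OCc3ccccc3)c(OC)c2)cc(OC)c1OCc1ccccc1 | intermediate (not isolated)
15 | (7R,7′R,8S,8′S)-4,4′-di-O-benzylsyringaresinol | COc1cc([C@@H]2OC[C@@H]3[C@H]2CO[C@H]3c2cc(OC)c(OCc3ccccc3)c(OC)c2)cc(OC)c1OCc1ccccc1 | intermediate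
16 | (7R,7′R,8S,8′S)-4-O-benzylsyringaresinol | COc1cc([C@@H]2OC[C@@H]3[C@H]2CO[C@H]3c2cc(OC)c(OCc3ccccc3)c(OC)c2)cc(OC)c1O | intermediate
17 | vanillin (4-hydroxy-3-methoxybenzaldehyde) | COc1cc(C=O)ccc1O | starting material
18 | 3-methoxy-4-(triisopropylsilyloxy)benzaldehyde | COc1cc(C=O)ccc1O[Si](C(C)C)(C(C)C)C(C)C | intermediate
19 | (4S)-4-benzyl-3-(chloroacetyl)-1,3-oxazolidin-2-one | O=C(CCl)N1C(=O)OC[C@@H]1Cc1ccccc1 | starting material
20 | 4-O-benzyl-4′-O-{2-[Xc(S)]-2-oxoethyl}syringaresinol | COc1cc([C@@H]2OC[C@@H]3[C@H]2CO[C@H]3c2cc(OC)c(OCc3ccccc3)c(OC)c2)cc(OC)c1OCC(=O)N1C(=O)OC[C@@H]1Cc1ccccc1 | intermediate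
21 | dibutylboron (Z)-enolate of 20 | COc1cc([C@@H]2OC[C@@H]3[C@H]2CO[C@H]3c2cc(OC)c(OCc3ccccc3)c(OC)c2)cc(OC)c1O/C=C(\OB(CCCC)CCCC)N1C(=O)OC[C@@H]1Cc1ccccc1 | intermediate (not isolated)
22 | 4-O-benzyl-4′-O-{(2S,3R)-1-[Xc(S)]-3-hydroxy-3-G-1-oxopropan-2-yl}syringaresinol | COc1cc([C@@H]2OC[C@@H]3[C@H]2CO[C@H]3c2cc(OC)c(OCc3ccccc3)c(OC)c2)cc(OC)c1O[C@H](C(=O)N1C(=O)OC[C@@H]1Cc1ccccc1)[C@H](O)c1ccc(O[Si](C(C)C)(C(C)C)C(C)C)c(OC)c1 | intermediate
23 | 4-O-benzyl-4′-O-{(2S,3S)-1-[Xc(S)]-3-(4-nitrobenzoyloxy)-3-G-1-oxopropan-2-yl}syringaresinol | COc1cc([C@@H]2OC[C@@H]3[C@H]2CO[C@H]3c2cc(OC)c(OCc3ccccc3)c(OC)c2)cc(OC)c1O[C@H](C(=O)N1C(=O)OC[C@@H]1Cc1ccccc1)[C@@H](OC(=O)c1ccc(cc1)[N+](=O)[O-])c1ccc(O[Si](C(C)C)(C(C)C)C(C)C)c(OC)c1 | intermediate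
24 | 4-O-benzyl-4′-O-{(1S,2R)-1,3-dihydroxy-1-G-propan-2-yl}syringaresinol | COc1cc([C@@H]2OC[C@@H]3[C@H]2CO[C@H]3c2cc(OC)c(OCc3ccccc3)c(OC)c2)cc(OC)c1O[C@H](CO)[C@@H](O)c1ccc(O[Si](C(C)C)(C(C)C)C(C)C)c(OC)c1 | intermediate
25 | 4-O-benzyl-4′-O-{(1S,2R)-1,3-bis(TBS-oxy)-1-G-propan-2-yl}syringaresinol | COc1cc([C@@H]2OC[C@@H]3[C@H]2CO[C@H]3c2cc(OC)c(OCc3ccccc3)c(OC)c2)cc(OC)c1O[C@H](CO[Si](C)(C)C(C)(C)C)[C@@H](O[Si](C)(C)C(C)(C)C)c1ccc(O[Si](C(C)C)(C(C)C)C(C)C)c(OC)c1 | intermediate
26 | 4′-O-{(1S,2R)-1,3-bis(TBS-oxy)-1-G-propan-2-yl}syringaresinol | COc1cc([C@@H]2OC[C@@H]3[C@H]2CO[C@H]3c2cc(OC)c(O)c(OC)c2)cc(OC)c1O[C@H](CO[Si](C)(C)C(C)(C)C)[C@@H](O[Si](C)(C)C(C)(C)C)c1ccc(O[Si](C(C)C)(C(C)C)C(C)C)c(OC)c1 | intermediate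
27 | 4-O-{2-[Xc(S)]-2-oxoethyl}-4′-O-{(1S,2R)-1,3-bis(TBS-oxy)-1-G-propan-2-yl}syringaresinol | COc1cc([C@@H]2OC[C@@H]3[C@H]2CO[C@H]3c2cc(OC)c(OCC(=O)N3C(=O)OC[C@@H]3Cc3ccccc3)c(OC)c2)cc(OC)c1O[C@H](CO[Si](C)(C)C(C)(C)C)[C@@H](O[Si](C)(C)C(C)(C)C)c1ccc(O[Si](C(C)C)(C(C)C)C(C)C)c(OC)c1 | intermediate
28 | 4-hydroxy-3-methoxybenzonitrile | COc1cc(C#N)ccc1O | starting material
29 | (4R)-4-benzyl-3-(chloroacetyl)-1,3-oxazolidin-2-one | O=C(CCl)N1C(=O)OC[C@H]1Cc1ccccc1 | starting material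
30 | 4-{2-[Xc(R)]-2-oxoethoxy}-3-methoxybenzonitrile | COc1cc(C#N)ccc1OCC(=O)N1C(=O)OC[C@H]1Cc1ccccc1 | intermediate
31 | dibutylboron (Z)-enolate of 30 | COc1cc(C#N)ccc1O/C=C(\OB(CCCC)CCCC)N1C(=O)OC[C@H]1Cc1ccccc1 | intermediate (not isolated)
32 | 4-{[(2R,3S)-1-[Xc(R)]-3-hydroxy-3-G-1-oxopropan-2-yl]oxy}-3-methoxybenzonitrile | COc1cc(C#N)ccc1O[C@@H](C(=O)N1C(=O)OC[C@H]1Cc1ccccc1)[C@@H](O)c1ccc(O[Si](C(C)C)(C(C)C)C(C)C)c(OC)c1 | intermediate
33 | 4-{[(2R,3R)-1-[Xc(R)]-3-(4-nitrobenzoyloxy)-3-G-1-oxopropan-2-yl]oxy}-3-methoxybenzonitrile | COc1cc(C#N)ccc1O[C@@H](C(=O)N1C(=O)OC[C@H]1Cc1ccccc1)[C@H](OC(=O)c1ccc(cc1)[N+](=O)[O-])c1ccc(O[Si](C(C)C)(C(C)C)C(C)C)c(OC)c1 | intermediate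
34 | 4-{[(1R,2S)-1,3-dihydroxy-1-G-propan-2-yl]oxy}-3-methoxybenzonitrile | COc1cc(C#N)ccc1O[C@@H](CO)[C@H](O)c1ccc(O[Si](C(C)C)(C(C)C)C(C)C)c(OC)c1 | intermediate
35 | 4-{[(1R,2S)-1,3-bis(TBS-oxy)-1-G-propan-2-yl]oxy}-3-methoxybenzonitrile | COc1cc(C#N)ccc1O[C@@H](CO[Si](C)(C)C(C)(C)C)[C@H](O[Si](C)(C)C(C)(C)C)c1ccc(O[Si](C(C)C)(C(C)C)C(C)C)c(OC)c1 | intermediate
36 | N-(diisobutylaluminio) aldimine of 37 | COc1cc(C=N[Al](CC(C)C)CC(C)C)ccc1O[C@@H](CO[Si](C)(C)C(C)(C)C)[C@H](O[Si](C)(C)C(C)(C)C)c1ccc(O[Si](C(C)C)(C(C)C)C(C)C)c(OC)c1 | intermediate (not isolated)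
37 | 4-{[(1R,2S)-1,3-bis(TBS-oxy)-1-G-propan-2-yl]oxy}-3-methoxybenzaldehyde | COc1cc(C=O)ccc1O[C@@H](CO[Si](C)(C)C(C)(C)C)[C@H](O[Si](C)(C)C(C)(C)C)c1ccc(O[Si](C(C)C)(C(C)C)C(C)C)c(OC)c1 | intermediate
38 | dibutylboron (Z)-enolate of 27 | COc1cc([C@@H]2OC[C@@H]3[C@H]2CO[C@H]3c2cc(OC)c(O/C=C(\OB(CCCC)CCCC)N3C(=O)OC[C@@H]3Cc3ccccc3)c(OC)c2)cc(OC)c1O[C@H](CO[Si](C)(C)C(C)(C)C)[C@@H](O[Si](C)(C)C(C)(C)C)c1ccc(O[Si](C(C)C)(C(C)C)C(C)C)c(OC)c1 | intermediate (not isolated)
39 | 4-O-{(2S,3R)-1-[Xc(S)]-3-hydroxy-1-oxo-3-(3-methoxy-4-{[(1R,2S)-1,3-bis(TBS-oxy)-1-G-propan-2-yl]oxy}phenyl)propan-2-yl}-4′-O-{(1S,2R)-1,3-bis(TBS-oxy)-1-G-propan-2-yl}syringaresinol | COc1cc([C@@H]2OC[C@@H]3[C@H]2CO[C@H]3c2cc(OC)c(O[C@H](C(=O)N3C(=O)OC[C@@H]3Cc3ccccc3)[C@H](O)c3ccc(O[C@@H](CO[Si](C)(C)C(C)(C)C)[C@H](O[Si](C)(C)C(C)(C)C)c4ccc(O[Si](C(C)C)(C(C)C)C(C)C)c(OC)c4)c(OC)c3)c(OC)c2)cc(OC)c1O[C@H](CO[Si](C)(C)C(C)(C)C)[C@@H](O[Si](C)(C)C(C)(C)C)c1ccc(O[Si](C(C)C)(C(C)C)C(C)C)c(OC)c1 | intermediate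
40 | 4-O-{(1R,2R)-1,3-dihydroxy-1-(3-methoxy-4-{[(1R,2S)-1,3-bis(TBS-oxy)-1-G-propan-2-yl]oxy}phenyl)propan-2-yl}-4′-O-{(1S,2R)-1,3-bis(TBS-oxy)-1-G-propan-2-yl}syringaresinol | COc1cc([C@@H]2OC[C@@H]3[C@H]2CO[C@H]3c2cc(OC)c(O[C@H](CO)[C@H](O)c3ccc(O[C@@H](CO[Si](C)(C)C(C)(C)C)[C@H](O[Si](C)(C)C(C)(C)C)c4ccc(O[Si](C(C)C)(C(C)C)C(C)C)c(OC)c4)c(OC)c3)c(OC)c2)cc(OC)c1O[C@H](CO[Si](C)(C)C(C)(C)C)[C@@H](O[Si](C)(C)C(C)(C)C)c1ccc(O[Si](C(C)C)(C(C)C)C(C)C)c(OC)c1 | intermediate
41 | CNP0316493.1: syringaresinol (7R,7′R,8S,8′S) carrying at O4 a threo-(7R,8R)-guaiacylglycerol-8-yl unit whose own 4-O bears an erythro-(7R,8S)-guaiacylglycerol-8-yl unit, and at O4′ an erythro-(7S,8R)-guaiacylglycerol-8-yl unit | COc1cc([C@@H](O)[C@H](CO)Oc2ccc([C@@H](O)[C@@H](CO)Oc3c(OC)cc([C@@H]4OC[C@@H]5[C@H]4CO[C@H]5c4cc(OC)c(O[C@H](CO)[C@@H](O)c5ccc(O)c(OC)c5)c(OC)c4)cc3OC)cc2OC)ccc1O | target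

**Totals**
Total step count: 27.
Longest linear sequence: 18 steps (steps 1–6, 9, 10, 12–18, 25–27).

**Steps most likely to fail**

Step 9. The double substitution may stall after one aryl transfer, the oxocarbenium ion may lose a proton to give an enol ether, the zinc reagent may attack an acetate carbonyl, or aryl delivery may occur in part from the concave face and give endo-aryl (epi) isomers. The fallback forms the aryl–C7 bonds by carbonyl addition and closes the rings afterwards. It sets out from 9: excess Grignard reagent 13 (THF, 0 °C → rt) adds to the hydroxy-aldehyde forms of the bis-lactol to give (2S,3S)-1,4-bis[4-(benzyloxy)-3,5-dimethoxyphenyl]-2,3-bis(hydroxymethyl)butane-1,4-diol F1 as a mixture of benzylic epimers. Camphorsulfonic acid in CH2Cl2 then closes both oxolane rings by capture of the syringyl-stabilised benzylic cations by the primary hydroxyls under equilibrating conditions. The exo,exo isomer is separated from any mono-epi isomer, and the sequence comes back to the route at 15.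

Step 14 (the same concern applies to step 21). The activated C7 oxygen may be lost together with the acidic C8 hydrogen next to the imide (dehydration to the α-aryloxy cinnamoyl imide), or the electron-rich benzylic oxyphosphonium may ionise so that inversion is incomplete. The fallback moves the inversion to a substrate without the imide. It sets out from 22: LiBH4 reduction gives the threo diol 4-O-benzyl-4′-O-{(1R,2R)-1,3-dihydroxy-1-G-propan-2-yl}syringaresinol F2. Selective silylation of the primary hydroxyl (TBSCl, imidazole, CH2Cl2) gives 4-O-benzyl-4′-O-{(1R,2R)-3-(TBS-oxy)-1-hydroxy-1-G-propan-2-yl}syringaresinol F3. Mitsunobu esterification (PPh3, DIAD, 4-nitrobenzoic acid) then gives the inverted ester 4-O-benzyl-4′-O-{(1S,2R)-3-(TBS-oxy)-1-(4-nitrobenzoyloxy)-1-G-propan-2-yl}syringaresinol F4. Reductive ester cleavage (i-Bu2AlH, CH2Cl2, −78 °C) gives the erythro alcohol 4-O-benzyl-4′-O-{(1S,2R)-3-(TBS-oxy)-1-hydroxy-1-G-propan-2-yl}syringaresinol F5, and silylation with TBSOTf/2,6-lutidine comes back to the route at 25. The same sequence applied to 32 would return at 35.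

Step 2. The radical dimerisation may give low mass balance, α-chlorination, or too much of the unsymmetrical dimer. The fallback builds the C8–C8′ bond by two enolate alkylations. It sets out from 3: Evans alkylation of its sodium enolate (NaN(SiMe3)2, THF, −78 °C) with tert-butyl bromoacetate gives tert-butyl (3S)-3-{[(4R)-4-benzyl-2-oxo-1,3-oxazolidin-3-yl]carbonyl}hex-5-enoate F6. LiBH4 removes the auxiliary to give tert-butyl (3S)-3-(hydroxymethyl)hex-5-enoate F7, which lactonises with p-toluenesulfonic acid in toluene to (4S)-4-(prop-2-en-1-yl)oxolan-2-one F8. Allylation of the lactone lithium enolate (LiN(i-Pr)2, THF, −78 °C; allyl bromide) anti to the existing substituent gives trans-(3S,4S)-3,4-di(prop-2-en-1-yl)oxolan-2-one F9. LiAlH4 reduction opens the lactone and comes back to the route at 6.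

**Further compounds**

F1 | step 9 | (2S,3S)-1,4-bis[4-(benzyloxy)-3,5-dimethoxyphenyl]-2,3-bis(hydroxymethyl)butane-1,4-diol (benzylic epimers) | COc1cc(C(O)[C@H](CO)[C@H](C(O)c2cc(OC)c(OCc3ccccc3)c(OC)c2)CO)cc(OC)c1OCc1ccccc1
F2 | step 14 | 4-O-benzyl-4′-O-{(1R,2R)-1,3-dihydroxy-1-G-propan-2-yl}syringaresinol | COc1cc([C@@H]2OC[C@@H]3[C@H]2CO[C@H]3c2cc(OC)c(OCc3ccccc3)c(OC)c2)cc(OC)c1O[C@H](CO)[C@H](O)c1ccc(O[Si](C(C)C)(C(C)C)C(C)C)c(OC)c1
F3 | step 14 | 4-O-benzyl-4′-O-{(1R,2R)-3-(TBS-oxy)-1-hydroxy-1-G-propan-2-yl}syringaresinol | COc1cc([C@@H]2OC[C@@H]3[C@H]2CO[C@H]3c2cc(OC)c(OCc3ccccc3)c(OC)c2)cc(OC)c1O[C@H](CO[Si](C)(C)C(C)(C)C)[C@H](O)c1ccc(O[Si](C(C)C)(C(C)C)C(C)C)c(OC)c1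
F4 | step 14 | 4-O-benzyl-4′-O-{(1S,2R)-3-(TBS-oxy)-1-(4-nitrobenzoyloxy)-1-G-propan-2-yl}syringaresinol | COc1cc([C@@H]2OC[C@@H]3[C@H]2CO[C@H]3c2cc(OC)c(OCc3ccccc3)c(OC)c2)cc(OC)c1O[C@H](CO[Si](C)(C)C(C)(C)C)[C@@H](OC(=O)c1ccc(cc1)[N+](=O)[O-])c1ccc(O[Si](C(C)C)(C(C)C)C(C)C)c(OC)c1
F5 | step 14 | 4-O-benzyl-4′-O-{(1S,2R)-3-(TBS-oxy)-1-hydroxy-1-G-propan-2-yl}syringaresinol | COc1cc([C@@H]2OC[C@@H]3[C@H]2CO[C@H]3c2cc(OC)c(OCc3ccccc3)c(OC)c2)cc(OC)c1O[C@H](CO[Si](C)(C)C(C)(C)C)[C@@H](O)c1ccc(O[Si](C(C)C)(C(C)C)C(C)C)c(OC)c1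
F6 | step 2 | tert-butyl (3S)-3-{[(4R)-4-benzyl-2-oxo-1,3-oxazolidin-3-yl]carbonyl}hex-5-enoate | C=CC[C@H](C(=O)N1C(=O)OC[C@H]1Cc1ccccc1)CC(=O)OC(C)(C)C
F7 | step 2 | tert-butyl (3S)-3-(hydroxymethyl)hex-5-enoate | C=CC[C@H](CO)CC(=O)OC(C)(C)C
F8 | step 2 | (4S)-4-(prop-2-en-1-yl)oxolan-2-one | C=CC[C@@H]1COC(=O)C1
F9 | step 2 | (3S,4S)-3,4-di(prop-2-en-1-yl)oxolan-2-one | C=CC[C@@H]1COC(=O)[C@H]1CC=C
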